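**Retrosynthetic overview** (listed from the fragments up to the target)
1. Biaryl bond: 5-bromo-2,4-dimethoxypyridine 1 and the inexpensive bulk arene 4-methoxyphenylboronic acid 2 are the fragments of biaryl 3 (Suzuki–Miyaura).
2. Key disconnection, ketone C–C bond: meso-2,4-dimethylglutaric anhydride 4 is opened enantioselectively by the C3-metalated forms 5 and 6 of 3 under chiral rhodium catalysis. This single symmetry-breaking step gives keto acid 7 with the acyl–pyridine bond and both methyl stereocentres.
3. C5–C6 bond: the carboxyl carbon of 7 becomes the C5 methylene (alcohol 8, iodide 9) and is joined sp3–sp2 to (E)-1-bromopropene 10 to give 11.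
4. Last disconnection: the three O–CH3 bonds of 11; global demethylation unveils the 4-hydroxy-2-pyridone and the phenol of tolypyridone C 12.
5. Rings: none is constructed. The pyridine and benzene rings are bought and joined first, the anhydride ring is opened second, and the pyridone tautomer appears only in the last step.

Assumption: 1, 2, 4 (pure meso isomer) and 10 (pure E isomer) are taken as catalogue chemicals, and the ligand antipode written in step 2 is the one assumed to give 7 (the sense of induction has to be confirmed in a trial run).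

**Route**

Step 1
Reactants: 1 5-bromo-2,4-dimethoxypyridine; 2 4-methoxyphenylboronic acid
Product: 3 2,4-dimethoxy-5-(4-methoxyphenyl)pyridine
Conditions: Pd(PPh3)4 (3 mol %), K2CO3, dioxane/H2O (4:1), 90 °C
Reagents that add atoms: none
Why: Suzuki–Miyaura cross-coupling, in which zerovalent palladium inserts into the C5–Br bond and the arylboronate transfers the 4-methoxyphenyl group; the methoxy groups are inert and no stereocentre is formed.

Step 2
Reactants: 3 2,4-dimethoxy-5-(4-methoxyphenyl)pyridine; 4 meso-2,4-dimethylglutaric anhydride, (3R,5S)-3,5-dimethyloxane-2,6-dione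
Product: 7 (2R,4S)-5-[2,4-dimethoxy-5-(4-methoxyphenyl)pyridin-3-yl]-2,4-dimethyl-5-oxopentanoic acid, via C3-lithiated pyridine 5 (not isolated), via pyridin-3-ylzinc chloride 6 (not isolated)
Conditions: n-BuLi, THF, −78 to −30 °C; ZnCl2, −30 °C to rt; then 4, [Rh(cod)Cl]2 (4 mol %), (S)-t-Bu-PHOX [(S)-4-tert-butyl-2-(2-diphenylphosphinophenyl)-4,5-dihydrooxazole] (9 mol %), THF, 50 °C; 1 M HCl work-up
Reagents that add atoms: none
Why: Proposed new method: directed ortho-lithiation at the C3–H flanked by the two methoxy groups and transmetalation give arylzinc 6, and monovalent rhodium carrying the chiral phosphinooxazoline should insert into one of the two enantiotopic acyl C–O bonds of meso anhydride 4 (the one next to the S carbon), the resulting acyl trivalent rhodium carboxylate then being arylated by 6 and reductively eliminated to the ketone, so that the cis relationship of the methyl groups comes from 4 and the absolute configuration of both centres is fixed by the catalyst in the ring-opening; the closest known reaction type is anhydride cross-coupling, namely the rhodium/phosphinooxazoline-catalysed enantioselective desymmetrisation of this same anhydride with alkylzinc halides and the rhodium- or palladium-catalysed arylation of meso succinic anhydrides with arylzinc reagents.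

Step 3
Reactants: 7 (2R,4S)-5-[2,4-dimethoxy-5-(4-methoxyphenyl)pyridin-3-yl]-2,4-dimethyl-5-oxopentanoic acid
Product: 8 (2S,4R)-1-[2,4-dimethoxy-5-(4-methoxyphenyl)pyridin-3-yl]-5-hydroxy-2,4-dimethylpentan-1-one
Conditions: BH3·SMe2 (1.5 equiv), THF, 0 °C; then H2O
Reagents that add atoms: none
Why: Chemoselective borane reduction, in which the acid is activated as an acyloxyborane and is reduced far faster than the twisted, di-ortho-substituted and α-branched aryl ketone; neither stereocentre is touched.

Step 4
Reactants: 8 (2S,4R)-1-[2,4-dimethoxy-5-(4-methoxyphenyl)pyridin-3-yl]-5-hydroxy-2,4-dimethylpentan-1-one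
Product: 9 (2S,4R)-1-[2,4-dimethoxy-5-(4-methoxyphenyl)pyridin-3-yl]-5-iodo-2,4-dimethylpentan-1-one
Conditions: PPh3, I2, imidazole, CH2Cl2, 0 °C to rt
Reagents that add atoms: iodine, [I][I]
Why: Appel-type iodination, in which the primary alcohol is activated as an alkoxyphosphonium ion and displaced by iodide in an SN2 step at the CH2 carbon, away from both stereocentres.

Step 5
Reactants: 9 (2S,4R)-1-[2,4-dimethoxy-5-(4-methoxyphenyl)pyridin-3-yl]-5-iodo-2,4-dimethylpentan-1-one; 10 (E)-1-bromoprop-1-ene
Product: 11 (2S,4S,6E)-1-[2,4-dimethoxy-5-(4-methoxyphenyl)pyridin-3-yl]-2,4-dimethyloct-6-en-1-one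
Conditions: 10 (2.5 equiv), NiI2 (10 mol %), 4,4'-di-tert-butyl-2,2'-bipyridine (10 mol %), Mn powder (2 equiv), NaI (25 mol %), N,N-dimethylacetamide, 30 °C, sealed tube
Reagents that add atoms: none
Why: Nickel-catalysed reductive cross-electrophile coupling (sp3–sp2), in which the alkenyl bromide adds to zerovalent nickel with retention of the E geometry, the primary alkyl radical from 9 is captured and reductive elimination forms the C5–C6 bond; the radical sits on a CH2, so no stereocentre is at risk, and the hindered ketone is tolerated.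

Step 6
Reactants: 11 (2S,4S,6E)-1-[2,4-dimethoxy-5-(4-methoxyphenyl)pyridin-3-yl]-2,4-dimethyloct-6-en-1-one
Product: 12 tolypyridone C, 3-[(2S,4S,6E)-2,4-dimethyloct-6-enoyl]-4-hydroxy-5-(4-hydroxyphenyl)pyridin-2(1H)-one
Conditions: BBr3 (6 equiv), CH2Cl2, −78 to 0 °C; then H2O
Reagents that add atoms: none
Why: Lewis-acid ether cleavage with BBr3, in which bromide attacks each boron-activated O–CH3 (the chelated 4-methoxy first, then the 2-methoxy and the anisole) and the 2-hydroxypyridine tautomerises to the 2-pyridone on work-up; the isolated E-alkene and the α-stereocentre, held in the chelated vinylogous acid, should survive the low temperature.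

**Compound list**
1 | 5-bromo-2,4-dimethoxypyridine | COc1cc(OC)c(Br)cn1 | starting material
2 | 4-methoxyphenylboronic acid | COc1ccc(B(O)O)cc1 | starting material
3 | 2,4-dimethoxy-5-(4-methoxyphenyl)pyridine | COc1ccc(-c2cnc(OC)cc2OC)cc1 | intermediate
4 | meso-2,4-dimethylglutaric anhydride, (3R,5S)-3,5-dimethyloxane-2,6-dione | O1C(=O)[C@H](C)C[C@H](C)C1=O | starting material
5 | [2,4-dimethoxy-5-(4-methoxyphenyl)pyridin-3-yl]lithium (formed in the flask, not isolated) | COc1ccc(-c2cnc(OC)c([Li])c2OC)cc1 | intermediate
6 | [2,4-dimethoxy-5-(4-methoxyphenyl)pyridin-3-yl]zinc chloride (formed in the flask, not isolated) | COc1ccc(-c2cnc(OC)c([Zn]Cl)c2OC)cc1 | intermediate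
7 | (2R,4S)-5-[2,4-dimethoxy-5-(4-methoxyphenyl)pyridin-3-yl]-2,4-dimethyl-5-oxopentanoic acid | OC(=O)[C@H](C)C[C@H](C)C(=O)c1c(OC)c(-c2ccc(OC)cc2)cnc1OC | intermediate
8 | (2S,4R)-1-[2,4-dimethoxy-5-(4-methoxyphenyl)pyridin-3-yl]-5-hydroxy-2,4-dimethylpentan-1-one | OC[C@H](C)C[C@H](C)C(=O)c1c(OC)c(-c2ccc(OC)cc2)cnc1OC | intermediate
9 | (2S,4R)-1-[2,4-dimethoxy-5-(4-methoxyphenyl)pyridin-3-yl]-5-iodo-2,4-dimethylpentan-1-one | IC[C@H](C)C[C@H](C)C(=O)c1c(OC)c(-c2ccc(OC)cc2)cnc1OC | intermediate
10 | (E)-1-bromoprop-1-ene | C/C=C/Br | starting material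
11 | (2S,4S,6E)-1-[2,4-dimethoxy-5-(4-methoxyphenyl)pyridin-3-yl]-2,4-dimethyloct-6-en-1-one | C/C=C/C[C@H](C)C[C@H](C)C(=O)c1c(OC)c(-c2ccc(OC)cc2)cnc1OC | intermediate
12 | tolypyridone C, 3-[(2S,4S,6E)-2,4-dimethyloct-6-enoyl]-4-hydroxy-5-(4-hydroxyphenyl)pyridin-2(1H)-one | C/C=C/C[C@H](C)C[C@H](C)C(=O)c1c(O)c(-c2ccc(O)cc2)c[nH]c1=O | target

**Step count and risks**
Total steps: 6. Longest linear sequence: 6 (1 → 3 → 7 → 8 → 9 → 11 → 12).

Most likely to fail, step 2: the di-ortho-substituted heteroarylzinc may transmetalate slowly to the acyl rhodium species, so decarbonylation or low enantioselectivity is possible. The fallback sets out from 4 and comes back to the route at 8. The symmetry of 4 is broken instead by alkaloid-catalysed methanolysis: MeOH with (DHQD)2AQN or its pseudoenantiomer (whichever delivers the needed hemiester) in Et2O at −20 °C gives (2R,4S)-5-methoxy-2,4-dimethyl-5-oxopentanoic acid F1. BH3·SMe2 reduces its free acid to methyl (2S,4R)-5-hydroxy-2,4-dimethylpentanoate F2, which closes with catalytic TsOH in toluene to (3S,5R)-3,5-dimethyloxan-2-one F3. Aryllithium 5, made from 3 and n-BuLi as in step 2, adds once to F3 at −78 °C (the lithium lactolate resists a second addition), and dilute HCl work-up gives 8. Compound 7 and step 3 are bypassed and the route resumes at step 4.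

Second, step 5: the cross-electrophile coupling may give homodimers, reduction of the iodide or some E/Z erosion. The fallback sets out from 9 and comes back at 11. Zinc dust with LiCl in THF at 40 °C inserts into the C–I bond to give [(2R,4S)-5-[2,4-dimethoxy-5-(4-methoxyphenyl)pyridin-3-yl]-2,4-dimethyl-5-oxopentyl]zinc iodide F4, which tolerates the hindered ketone. A stereoretentive Negishi coupling of F4 with 10 under Pd(PPh3)4 (5 mol %) in THF at 40 °C then gives 11.

Third, step 6: BBr3 or adventitious HBr may add to or isomerise the alkene, or leave the 2-methoxy group partly intact. The fallback sets out from 11 and comes back at 12, replacing the all-Lewis-acid cleavage by a chelation-controlled cleavage followed by nucleophilic dealkylation. BCl3 (1.1 equiv, CH2Cl2, −78 °C) removes only the 4-O-methyl next to the ketone and gives (2S,4S,6E)-1-[4-hydroxy-2-methoxy-5-(4-methoxyphenyl)pyridin-3-yl]-2,4-dimethyloct-6-en-1-one F5. NaSEt in DMF at 110 °C then removes the two remaining methyl groups by SN2 attack at carbon; the 4-oxido ketone is an enolate-type anion that shields the α-stereocentre from epimerisation, and the alkene is not exposed to acid. Acidification gives 12.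

**Further compounds**
F1 | step 2 | (2R,4S)-5-methoxy-2,4-dimethyl-5-oxopentanoic acid | OC(=O)[C@H](C)C[C@H](C)C(=O)OC
F2 | step 2 | methyl (2S,4R)-5-hydroxy-2,4-dimethylpentanoate | OC[C@H](C)C[C@H](C)C(=O)OC
F3 | step 2 | (3S,5R)-3,5-dimethyloxan-2-one | O1C[C@H](C)C[C@H](C)C1=O
F4 | step 5 | [(2R,4S)-5-[2,4-dimethoxy-5-(4-methoxyphenyl)pyridin-3-yl]-2,4-dimethyl-5-oxopentyl]zinc iodide | I[Zn]C[C@H](C)C[C@H](C)C(=O)c1c(OC)c(-c2ccc(OC)cc2)cnc1OC
F5 | step 6 | (2S,4S,6E)-1-[4-hydroxy-2-methoxy-5-(4-methoxyphenyl)pyridin-3-yl]-2,4-dimethyloct-6-en-1-one | C/C=C/C[C@H](C)C[C@H](C)C(=O)c1c(O)c(-c2ccc(OC)cc2)cnc1OC
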